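**Strategy.** Ring A is opened at C1–C2 (eudesmane numbering), the bond between the free carbinol carbon next to quaternary C10 and the ring methylene. The key step, a silyl-triflate-driven intramolecular Mukaiyama aldol, exploits the syn-1,3-dioxygenation C1(OH)/C3(O-acyl) across C2 together with the C4 exocyclic methylene, the retron of a β-silyloxy α'-methylene ketone. It closes ring A onto a finished ring B, forms C1–C2, sets C1 and silylates O1 in one operation. Its precursor is a cyclohexane with a non-enolisable aldehyde (C1) on C10 and a 3-oxobut-1-en-2-yl group on C5, built by a catalytic enantioselective Diels–Alder reaction.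

Key step: step 10

Remark on numbering: eudesmane locants are used for ring atoms throughout (C10 quaternary methyl carbon, C5 ring-fusion CH, C4/C15 methylidene, C3 ester carbinol, C1 free carbinol, C7 isopropyl carbon, C8 ring B carbinol); TBS = tert-butyldimethylsilyl.

Assumption: the oxazaborolidinium catalyst from (S)-diphenylprolinol is taken to expose the enal face that gives the (1R,6R) cycloadduct (formyl C–H···O binding model); should the opposite sense arise, the mirror-image catalyst would be used.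

Step 1
Reactants: 1 3-methylbut-1-yne; 2 ethene
Product: 3 4-methyl-3-methylidenepent-1-ene (2-isopropylbuta-1,3-diene)
Conditions: second-generation Grubbs catalyst RuCl2(=CHPh)(H2IMes)(PCy3) (2 mol%), ethene (1 atm), toluene, 80 °C; distil
Reagents that add atoms: none
Why: Ethene–alkyne cross enyne metathesis should convert the terminal alkyne into the 2-substituted 1,3-diene with full atom economy.

Step 2
Reactants: 3 4-methyl-3-methylidenepent-1-ene; 4 ethyl (2E)-3-methyl-4-oxobut-2-enoate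
Product: 5 ethyl (1R,6R)-6-formyl-6-methyl-3-(propan-2-yl)cyclohex-3-ene-1-carboxylate
Conditions: o-tolyl oxazaborolidine from (S)-α,α-diphenylprolinol (20 mol%), Tf2NH (16 mol%), CH2Cl2, −78 → −20 °C
Reagents that add atoms: none
Why: Catalytic enantioselective Diels–Alder reaction of an α-methyl enal: the N-protonated oxazaborolidinium binds the formyl group and shields one enal face, the formyl-bearing carbon (C10) ends para to the isopropyl-bearing diene carbon, and the E dienophile fixes the C1 and C4 carbons trans, so quaternary C10 and C5 are set together.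

Step 3
Reactants: 5 ethyl (1R,6R)-6-formyl-6-methyl-3-(propan-2-yl)cyclohex-3-ene-1-carboxylate
Product: 6 ethyl (1R,6R)-6-(dimethoxymethyl)-6-methyl-3-(propan-2-yl)cyclohex-3-ene-1-carboxylate
Conditions: HC(OMe)3, MeOH, PPTS (cat.), rt
Reagents that add atoms: trimethyl orthoformate COC(OC)OC; methanol CO
Why: Acid-catalysed acetalisation with orthoformate as water scavenger should mask the neopentylic C1 aldehyde against borane and the later organometallic reagents.

Step 4
Reactants: 6 ethyl (1R,6R)-6-(dimethoxymethyl)-6-methyl-3-(propan-2-yl)cyclohex-3-ene-1-carboxylate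
Product: 8 ethyl (1R,2R,4S,5R)-2-(dimethoxymethyl)-4-hydroxy-2-methyl-5-(propan-2-yl)cyclohexane-1-carboxylate, via alkylborane 7 (not isolated)
Conditions: BH3·THF, THF, 0 °C; then 30% H2O2, aq NaOH, 0 °C
Reagents that add atoms: hydrogen peroxide OO
Why: Hydroboration–oxidation: boron should add to the less substituted C8 and hydrogen to C7, syn and from the face opposite the pseudoaxial C10 methyl of the half-chair that keeps the C1 and C4 groups equatorial, and oxidation with retention then gives the 8-OH trans to the 7-isopropyl group (C7 R, C8 S).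

Step 5
Reactants: 8 ethyl (1R,2R,4S,5R)-2-(dimethoxymethyl)-4-hydroxy-2-methyl-5-(propan-2-yl)cyclohexane-1-carboxylate
Product: 9 ethyl (1R,2R,4S,5R)-4-[(tert-butyldimethylsilyl)oxy]-2-(dimethoxymethyl)-2-methyl-5-(propan-2-yl)cyclohexane-1-carboxylate
Conditions: TBSCl, imidazole, DMAP (cat.), DMF, 40 °C
Reagents that add atoms: tert-butyldimethylsilyl chloride CC(C)(C)[Si](C)(C)Cl
Why: Silyl ether formation protects O8 through the organometallic, olefination and acylation steps and lets all silyl groups be removed in one final operation.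

Step 6
Reactants: 9 ethyl (1R,2R,4S,5R)-4-[(tert-butyldimethylsilyl)oxy]-2-(dimethoxymethyl)-2-methyl-5-(propan-2-yl)cyclohexane-1-carboxylate
Product: 10 (1R,2R,4S,5R)-4-[(tert-butyldimethylsilyl)oxy]-2-(dimethoxymethyl)-N-methoxy-N,2-dimethyl-5-(propan-2-yl)cyclohexane-1-carboxamide
Conditions: MeNH(OMe)·HCl, i-PrMgCl, THF, −20 → 0 °C
Reagents that add atoms: N,O-dimethylhydroxylamine hydrochloride CNOC.Cl
Why: Weinreb amide formation by aminolysis of the ester with the chloromagnesium amide prepares C4 for a single acyl substitution, with C5 remaining in its thermodynamically preferred equatorial configuration.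

Step 7
Reactants: 10 (1R,2R,4S,5R)-4-[(tert-butyldimethylsilyl)oxy]-2-(dimethoxymethyl)-N-methoxy-N,2-dimethyl-5-(propan-2-yl)cyclohexane-1-carboxamide
Product: 11 1-[(1R,2R,4S,5R)-4-[(tert-butyldimethylsilyl)oxy]-2-(dimethoxymethyl)-2-methyl-5-(propan-2-yl)cyclohexyl]-2-ethoxyprop-2-en-1-one
Conditions: ethyl vinyl ether, t-BuLi, THF, −78 → 0 °C; then 10, −78 → −20 °C; aq NH4Cl
Reagents that add atoms: 1-ethoxyvinyllithium [Li]C(=C)OCC (made in the flask from ethyl vinyl ether C=COCC)
Why: Weinreb ketone synthesis: acyl substitution by 1-ethoxyvinyllithium, an acetyl anion equivalent that brings C3 and C2, should stop cleanly at the ketone stage.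

Step 8
Reactants: 11 1-[(1R,2R,4S,5R)-4-[(tert-butyldimethylsilyl)oxy]-2-(dimethoxymethyl)-2-methyl-5-(propan-2-yl)cyclohexyl]-2-ethoxyprop-2-en-1-one
Product: 12 tert-butyl{[(1S,2R,4S,5R)-5-(dimethoxymethyl)-4-(3-ethoxybuta-1,3-dien-2-yl)-5-methyl-2-(propan-2-yl)cyclohexyl]oxy}dimethylsilane
Conditions: Cp2TiMe2 (3 equiv), toluene, 65 °C, dark
Reagents that add atoms: dimethyltitanocene C[Ti](C)(C1C=CC=C1)C1C=CC=C1
Why: Petasis methylenation should turn the hindered, enolisable C4 ketone into the C4=C15 methylidene under non-basic conditions that leave acetal, silyl ether and enol ether intact.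

Step 9
Reactants: 12 tert-butyl{[(1S,2R,4S,5R)-5-(dimethoxymethyl)-4-(3-ethoxybuta-1,3-dien-2-yl)-5-methyl-2-(propan-2-yl)cyclohexyl]oxy}dimethylsilane
Product: 13 (1R,2R,4R,5S)-5-[(tert-butyldimethylsilyl)oxy]-1-methyl-2-(3-oxobut-1-en-2-yl)-4-(propan-2-yl)cyclohexane-1-carbaldehyde
Conditions: TsOH·H2O (10 mol%), acetone/H2O 10:1, rt
Reagents that add atoms: water O
Why: Mild acid hydrolysis should unmask both the dimethyl acetal (C1 aldehyde) and the enol ether (C3 methyl ketone) while the secondary silyl ether survives.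

Step 10
Reactants: 13 (1R,2R,4R,5S)-5-[(tert-butyldimethylsilyl)oxy]-1-methyl-2-(3-oxobut-1-en-2-yl)-4-(propan-2-yl)cyclohexane-1-carbaldehyde
Product: 15 (4R,4aR,6S,7R,8aR)-4,6-bis[(tert-butyldimethylsilyl)oxy]-4a-methyl-1-methylidene-7-(propan-2-yl)octahydronaphthalen-2(1H)-one, via silyl enol ether 14 (not isolated)
Conditions: TBSOTf (1.5 equiv), i-Pr2NEt (2.5 equiv), CH2Cl2 (0.01 M), −78 → −30 °C; aq NaHCO3
Reagents that add atoms: tert-butyldimethylsilyl triflate CC(C)(C)[Si](C)(C)OS(=O)(=O)C(F)(F)F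
Why: Silylative intramolecular Mukaiyama aldol: TBSOTf/i-Pr2NEt first converts the methyl ketone, whose only enolisable position is C2, into 2-silyloxydiene 14, TBSOTf then activates the non-enolisable C1 aldehyde as a silyloxocarbenium ion, C2 attacks it and the resulting C3 oxocarbenium ion releases its silyl group, so the net change is C1–C2 bond formation with silyl transfer to O1. The closest known reaction type is the silyl triflate/amine-promoted silylative cycloaldolisation of aldehydes tethered to enol silanes formed in situ (one-pot enol silane formation–Mukaiyama aldol). Ring A closes in a 6-(enolexo)-exo-trig mode through a chair, the ring B chair holding the C1 aldehyde and the C4 side chain trans-diequatorial. The new stereocentre C1 is substrate-controlled in an open, non-chelated transition state in which the bulky silylated oxygen takes the equatorial position, away from the axial hydrogens at C5 and C9 and from the enol silane oxygen, which should give the 1R (1β) silyl ether. The step needs site selectivity for C2 over C15 of the silyloxydiene, secured because only attack through C2 gives an oxygen-stabilised cation and a six-membered ring, and it needs the β-silyloxy ketone to persist, secured by low temperature and a non-nucleophilic base that disfavour elimination to the C1=C2 enone.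

Step 11
Reactants: 15 (4R,4aR,6S,7R,8aR)-4,6-bis[(tert-butyldimethylsilyl)oxy]-4a-methyl-1-methylidene-7-(propan-2-yl)octahydronaphthalen-2(1H)-one
Product: 16 (2S,4R,4aR,6S,7R,8aS)-4,6-bis[(tert-butyldimethylsilyl)oxy]-4a-methyl-1-methylidene-7-(propan-2-yl)decahydronaphthalen-2-ol
Conditions: NaBH4, CeCl3·7H2O, MeOH, −78 °C
Reagents that add atoms: none
Why: Luche reduction: 1,2-selective hydride addition to the enone along the axial trajectory on the open α face of the chair should give the equatorial 3β-alcohol (C3 S).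

Step 12
Reactants: 17 caffeic acid, (2E)-3-(3,4-dihydroxyphenyl)prop-2-enoic acid
Product: 19 (2E)-3-{3,4-bis[(tert-butyldimethylsilyl)oxy]phenyl}prop-2-enoic acid, via tris-silyl caffeate 18 (not isolated)
Conditions: TBSCl (3.3 equiv), imidazole, DMF, rt; then AcOH/THF/H2O, rt
Reagents that add atoms: tert-butyldimethylsilyl chloride CC(C)(C)[Si](C)(C)Cl
Why: Exhaustive silylation followed by selective hydrolysis of the labile silyl ester should leave both phenols protected and the carboxylic acid free.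

Step 13
Reactants: 16 (2S,4R,4aR,6S,7R,8aS)-4,6-bis[(tert-butyldimethylsilyl)oxy]-4a-methyl-1-methylidene-7-(propan-2-yl)decahydronaphthalen-2-ol; 19 (2E)-3-{3,4-bis[(tert-butyldimethylsilyl)oxy]phenyl}prop-2-enoic acid
Product: 20 (2S,4R,4aR,6S,7R,8aS)-4,6-bis[(tert-butyldimethylsilyl)oxy]-4a-methyl-1-methylidene-7-(propan-2-yl)decahydronaphthalen-2-yl (2E)-3-{3,4-bis[(tert-butyldimethylsilyl)oxy]phenyl}prop-2-enoate
Conditions: DCC, DMAP (cat.), CH2Cl2, 0 °C → rt
Reagents that add atoms: none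
Why: Steglich esterification of the only free hydroxyl, the allylic 3-OH, installs the (E)-caffeoyl unit without touching a stereocentre.

Step 14
Reactants: 20 (2S,4R,4aR,6S,7R,8aS)-4,6-bis[(tert-butyldimethylsilyl)oxy]-4a-methyl-1-methylidene-7-(propan-2-yl)decahydronaphthalen-2-yl (2E)-3-{3,4-bis[(tert-butyldimethylsilyl)oxy]phenyl}prop-2-enoate
Product: 21 (2S,4R,4aR,6S,7R,8aS)-4,6-dihydroxy-4a-methyl-1-methylidene-7-(propan-2-yl)decahydronaphthalen-2-yl (2E)-3-(3,4-dihydroxyphenyl)prop-2-enoate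
Conditions: HF·pyridine, pyridine/THF, 0 °C → rt
Reagents that add atoms: none
Why: Fluoride-mediated desilylation under non-basic conditions should free the two secondary alcohols and the catechol without ester cleavage, and acyl migration is excluded because the 1- and 3-oxygens are both equatorial on the rigid trans-decalin.

**Compound list**

1 | 3-methylbut-1-yne | CC(C)C#C | starting material
2 | ethene | C=C | starting material
3 | 4-methyl-3-methylidenepent-1-ene (2-isopropylbuta-1,3-diene) | C=CC(=C)C(C)C | intermediate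
4 | ethyl (2E)-3-methyl-4-oxobut-2-enoate | O=C/C(C)=C/C(=O)OCC | starting material
5 | ethyl (1R,6R)-6-formyl-6-methyl-3-(propan-2-yl)cyclohex-3-ene-1-carboxylate | O=C[C@]1(C)CC=C(C(C)C)C[C@H]1C(=O)OCC | intermediate
6 | ethyl (1R,6R)-6-(dimethoxymethyl)-6-methyl-3-(propan-2-yl)cyclohex-3-ene-1-carboxylate | COC(OC)[C@]1(C)CC=C(C(C)C)C[C@H]1C(=O)OCC | intermediate
7 | alkylborane, ethyl (1R,2R,4S,5S)-4-boranyl-2-(dimethoxymethyl)-2-methyl-5-(propan-2-yl)cyclohexane-1-carboxylate (BH2 where 8 carries OH; not isolated) | COC(OC)[C@]1(C)C[C@H](B)[C@@H](C(C)C)C[C@H]1C(=O)OCC | intermediate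
8 | ethyl (1R,2R,4S,5R)-2-(dimethoxymethyl)-4-hydroxy-2-methyl-5-(propan-2-yl)cyclohexane-1-carboxylate | COC(OC)[C@]1(C)C[C@H](O)[C@@H](C(C)C)C[C@H]1C(=O)OCC | intermediate
9 | ethyl (1R,2R,4S,5R)-4-[(tert-butyldimethylsilyl)oxy]-2-(dimethoxymethyl)-2-methyl-5-(propan-2-yl)cyclohexane-1-carboxylate | COC(OC)[C@]1(C)C[C@H](O[Si](C)(C)C(C)(C)C)[C@@H](C(C)C)C[C@H]1C(=O)OCC | intermediate
10 | (1R,2R,4S,5R)-4-[(tert-butyldimethylsilyl)oxy]-2-(dimethoxymethyl)-N-methoxy-N,2-dimethyl-5-(propan-2-yl)cyclohexane-1-carboxamide | COC(OC)[C@]1(C)C[C@H](O[Si](C)(C)C(C)(C)C)[C@@H](C(C)C)C[C@H]1C(=O)N(C)OC | intermediate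
11 | 1-[(1R,2R,4S,5R)-4-[(tert-butyldimethylsilyl)oxy]-2-(dimethoxymethyl)-2-methyl-5-(propan-2-yl)cyclohexyl]-2-ethoxyprop-2-en-1-one | COC(OC)[C@]1(C)C[C@H](O[Si](C)(C)C(C)(C)C)[C@@H](C(C)C)C[C@H]1C(=O)C(=C)OCC | intermediate
12 | tert-butyl{[(1S,2R,4S,5R)-5-(dimethoxymethyl)-4-(3-ethoxybuta-1,3-dien-2-yl)-5-methyl-2-(propan-2-yl)cyclohexyl]oxy}dimethylsilane | COC(OC)[C@]1(C)C[C@H](O[Si](C)(C)C(C)(C)C)[C@@H](C(C)C)C[C@H]1C(=C)C(=C)OCC | intermediate
13 | (1R,2R,4R,5S)-5-[(tert-butyldimethylsilyl)oxy]-1-methyl-2-(3-oxobut-1-en-2-yl)-4-(propan-2-yl)cyclohexane-1-carbaldehyde | O=C[C@]1(C)C[C@H](O[Si](C)(C)C(C)(C)C)[C@@H](C(C)C)C[C@H]1C(=C)C(C)=O | intermediate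
14 | silyl enol ether, (1R,2S,4R,5S)-5-[(tert-butyldimethylsilyl)oxy]-2-{3-[(tert-butyldimethylsilyl)oxy]buta-1,3-dien-2-yl}-1-methyl-4-(propan-2-yl)cyclohexane-1-carbaldehyde (not isolated) | O=C[C@]1(C)C[C@H](O[Si](C)(C)C(C)(C)C)[C@@H](C(C)C)C[C@H]1C(=C)C(=C)O[Si](C)(C)C(C)(C)C | intermediate
15 | (4R,4aR,6S,7R,8aR)-4,6-bis[(tert-butyldimethylsilyl)oxy]-4a-methyl-1-methylidene-7-(propan-2-yl)octahydronaphthalen-2(1H)-one | C=C1C(=O)C[C@@H](O[Si](C)(C)C(C)(C)C)[C@]2(C)C[C@H](O[Si](C)(C)C(C)(C)C)[C@@H](C(C)C)C[C@@H]12 | intermediate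
16 | (2S,4R,4aR,6S,7R,8aS)-4,6-bis[(tert-butyldimethylsilyl)oxy]-4a-methyl-1-methylidene-7-(propan-2-yl)decahydronaphthalen-2-ol | C=C1[C@@H](O)C[C@@H](O[Si](C)(C)C(C)(C)C)[C@]2(C)C[C@H](O[Si](C)(C)C(C)(C)C)[C@@H](C(C)C)C[C@@H]12 | intermediate
17 | caffeic acid, (2E)-3-(3,4-dihydroxyphenyl)prop-2-enoic acid | OC(=O)/C=C/c1ccc(O)c(O)c1 | starting material
18 | tris-silyl caffeate, tert-butyldimethylsilyl (2E)-3-{3,4-bis[(tert-butyldimethylsilyl)oxy]phenyl}prop-2-enoate (not isolated) | CC(C)(C)[Si](C)(C)OC(=O)/C=C/c1ccc(O[Si](C)(C)C(C)(C)C)c(O[Si](C)(C)C(C)(C)C)c1 | intermediate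
19 | (2E)-3-{3,4-bis[(tert-butyldimethylsilyl)oxy]phenyl}prop-2-enoic acid | OC(=O)/C=C/c1ccc(O[Si](C)(C)C(C)(C)C)c(O[Si](C)(C)C(C)(C)C)c1 | intermediate
20 | (2S,4R,4aR,6S,7R,8aS)-4,6-bis[(tert-butyldimethylsilyl)oxy]-4a-methyl-1-methylidene-7-(propan-2-yl)decahydronaphthalen-2-yl (2E)-3-{3,4-bis[(tert-butyldimethylsilyl)oxy]phenyl}prop-2-enoate | C=C1[C@@H](OC(=O)/C=C/c2ccc(O[Si](C)(C)C(C)(C)C)c(O[Si](C)(C)C(C)(C)C)c2)C[C@@H](O[Si](C)(C)C(C)(C)C)[C@]2(C)C[C@H](O[Si](C)(C)C(C)(C)C)[C@@H](C(C)C)C[C@@H]12 | intermediate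
21 | (2S,4R,4aR,6S,7R,8aS)-4,6-dihydroxy-4a-methyl-1-methylidene-7-(propan-2-yl)decahydronaphthalen-2-yl (2E)-3-(3,4-dihydroxyphenyl)prop-2-enoate (1β,8α-dihydroxyeudesm-4(15)-en-3β-yl caffeate) | C=C1[C@@H](OC(=O)/C=C/c2ccc(O)c(O)c2)C[C@@H](O)[C@]2(C)C[C@H](O)[C@@H](C(C)C)C[C@@H]12 | target

**Step count.** Total: 14 steps. Longest linear sequence: 13 steps (steps 1–11, 13 and 14).

**Steps most likely to fail**

Step 10 (key step). The silylated aldehyde may be attacked on its other face, giving the axial 1-silyl ether, or the β-silyloxy ketone may eliminate to the C1=C2 enone. The fallback replaces kinetic, silyl-trapped closure by thermodynamic control and sets out from 13. Catalytic KOt-Bu in THF/t-BuOH at −20 °C runs the aldol reversibly, so retro-aldol equilibration should funnel the material to the equatorial (4R)-β-hydroxy ketone F1. NaBH4/CeCl3·7H2O should then give the syn-1,3-diol F2. DCC/DMAP with 19 at 0 °C should acylate only the unhindered allylic 3-OH (the 1-OH is neopentylic) to give the mono-ester F3. HF·pyridine then gives 21, where the fallback rejoins the route.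

Step 2. Enantiofacial discrimination may be insufficient, or of the wrong sense, for this β-substituted α-methyl enal. The fallback replaces asymmetric catalysis by resolution and sets out from 3 and 4. An Et2AlCl-promoted Diels–Alder reaction gives racemic 5, that is 5 together with its enantiomer F4. Steps 3 and 4 carry the racemate on to 6 with its enantiomer F5 and, through borane 7 with its enantiomer F6, to 8 with its enantiomer F7. Burkholderia cepacia lipase with vinyl acetate in MTBE should acetylate the (4R)-carbinol F7 to the acetate F8, following the usual lipase preference for the (R)-configured secondary alcohol seen with menthol-type substrates. Unreacted 8 is separated and re-enters the route at 8.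

Step 8. Carbonyl methylenation may stall at the hindered, enolisable ketone, and the acid-labile ethoxydiene may be lost on prolonged heating. The fallback replaces carbonyl olefination by cross-coupling and sets out from 10. MeMgBr gives the methyl ketone F9. KHMDS/PhNTf2 at −78 °C should form the kinetic enol triflate F10 by deprotonation at the methyl group and not at the hindered ring CH. Stille coupling with tributyl(1-ethoxyvinyl)stannane [Pd(PPh3)4, LiCl, CuCl, DMSO] then gives 12, where the fallback rejoins the route.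

Further compounds
F1 | step 10 | (4R,4aR,6S,7R,8aR)-6-[(tert-butyldimethylsilyl)oxy]-4-hydroxy-4a-methyl-1-methylidene-7-(propan-2-yl)octahydronaphthalen-2(1H)-one | C=C1C(=O)C[C@@H](O)[C@]2(C)C[C@H](O[Si](C)(C)C(C)(C)C)[C@@H](C(C)C)C[C@@H]12
F2 | step 10 | (2S,4R,4aR,6S,7R,8aS)-6-[(tert-butyldimethylsilyl)oxy]-4a-methyl-1-methylidene-7-(propan-2-yl)decahydronaphthalene-2,4-diol | C=C1[C@@H](O)C[C@@H](O)[C@]2(C)C[C@H](O[Si](C)(C)C(C)(C)C)[C@@H](C(C)C)C[C@@H]12
F3 | step 10 | (2S,4R,4aR,6S,7R,8aS)-6-[(tert-butyldimethylsilyl)oxy]-4-hydroxy-4a-methyl-1-methylidene-7-(propan-2-yl)decahydronaphthalen-2-yl (2E)-3-{3,4-bis[(tert-butyldimethylsilyl)oxy]phenyl}prop-2-enoate | C=C1[C@@H](OC(=O)/C=C/c2ccc(O[Si](C)(C)C(C)(C)C)c(O[Si](C)(C)C(C)(C)C)c2)C[C@@H](O)[C@]2(C)C[C@H](O[Si](C)(C)C(C)(C)C)[C@@H](C(C)C)C[C@@H]12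
F4 | step 2 | ethyl (1S,6S)-6-formyl-6-methyl-3-(propan-2-yl)cyclohex-3-ene-1-carboxylate (enantiomer of 5) | O=C[C@@]1(C)CC=C(C(C)C)C[C@@H]1C(=O)OCC
F5 | step 2 | ethyl (1S,6S)-6-(dimethoxymethyl)-6-methyl-3-(propan-2-yl)cyclohex-3-ene-1-carboxylate (enantiomer of 6) | COC(OC)[C@@]1(C)CC=C(C(C)C)C[C@@H]1C(=O)OCC
F6 | step 2 | ethyl (1S,2S,4R,5R)-4-boranyl-2-(dimethoxymethyl)-2-methyl-5-(propan-2-yl)cyclohexane-1-carboxylate (enantiomer of alkylborane 7, not isolated) | COC(OC)[C@@]1(C)C[C@@H](B)[C@H](C(C)C)C[C@@H]1C(=O)OCC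
F7 | step 2 | ethyl (1S,2S,4R,5S)-2-(dimethoxymethyl)-4-hydroxy-2-methyl-5-(propan-2-yl)cyclohexane-1-carboxylate (enantiomer of 8) | COC(OC)[C@@]1(C)C[C@@H](O)[C@H](C(C)C)C[C@@H]1C(=O)OCC
F8 | step 2 | ethyl (1S,2S,4R,5S)-4-(acetyloxy)-2-(dimethoxymethyl)-2-methyl-5-(propan-2-yl)cyclohexane-1-carboxylate | COC(OC)[C@@]1(C)C[C@@H](OC(C)=O)[C@H](C(C)C)C[C@@H]1C(=O)OCC
F9 | step 8 | 1-[(1R,2R,4S,5R)-4-[(tert-butyldimethylsilyl)oxy]-2-(dimethoxymethyl)-2-methyl-5-(propan-2-yl)cyclohexyl]ethan-1-one | COC(OC)[C@]1(C)C[C@H](O[Si](C)(C)C(C)(C)C)[C@@H](C(C)C)C[C@H]1C(C)=O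
F10 | step 8 | 1-[(1R,2R,4S,5R)-4-[(tert-butyldimethylsilyl)oxy]-2-(dimethoxymethyl)-2-methyl-5-(propan-2-yl)cyclohexyl]ethenyl trifluoromethanesulfonate | COC(OC)[C@]1(C)C[C@H](O[Si](C)(C)C(C)(C)C)[C@@H](C(C)C)C[C@H]1C(=C)OS(=O)(=O)C(F)(F)F
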